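## Retrosynthetic overview

- Numbering: C1 is the CH2OH carbon on C2H, C3 carries the second CH2OH (C3'), C6 and C7 are the oxirane carbons, C12 bears the acetate, C15 is the terminal C(CH3)2. The route rests on the oxirane O–C6–C7: it is the epoxide of an (E)-C6=C7 alkene with CH3 and C8 on C7 and C5 on C6, the pattern left by syn-methylmetalation of a terminal alkyne with capture at C6.
- Key disconnection: C7–CH3 and C5–C6 (C4–C5 from oxirane) by Cp2ZrCl2-catalysed methylalumination of the C6–C15 enyne 10 and opening of oxirane by the derived alkenylalanate, giving the C4 alcohol 15.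
- C3–C4 by Negishi coupling of the C4 alkylzinc iodide with the (E)-2-iodobut-2-ene-1,4-diol bis-PMB ether 21 (from but-2-yne-1,4-diol). Enyne 10 comes from 5-(trimethylsilyl)pent-4-ynal by Wittig olefination (C10=C11), Brown allylboration (C12) and cross-metathesis (C14=C15).
- Ring order: the oxirane is the only ring. It is formed after the key step by C4–OH-directed asymmetric epoxidation of C6=C7; the key step closes no ring.
- End game: C12 silyl ether to acetate, then removal of the two PMB ethers.

Key step: step 7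

Assumption 1: the antipode of the bishydroxamic acid ligand in step 8 is the one whose facial preference on (E)-4-methylalk-3-en-1-ols gives the (6S,7S)-epoxide; both antipodes are available from (R,R)- and (S,S)-cyclohexane-1,2-diamine, and the sense is to be confirmed at compound 16.

Assumption 2: the allylborane of step 3 is specified through its precursor, (+)-B-methoxydiisopinocampheylborane of the (−)-α-pinene series, which by analogy with benzaldehyde and α-methyl enals should deliver allyl to the Re face of enal 4; the configuration of 6 is to be confirmed by Mosher ester analysis.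

## Route

Step 1
Reactants: 1 5-(trimethylsilyl)pent-4-yn-1-ol
Product: 2 5-(trimethylsilyl)pent-4-ynal
Conditions: PhI(OAc)2, TEMPO (10 mol %), CH2Cl2, rt
Reagents that add atoms: none
Why: The TEMPO/PhI(OAc)2 oxidation of a primary alcohol stops at the aldehyde and leaves the C-silyl alkyne untouched.

Step 2
Reactants: 2 5-(trimethylsilyl)pent-4-ynal; 3 2-(triphenylphosphoranylidene)propanal
Product: 4 (E)-2-methyl-7-(trimethylsilyl)hept-2-en-6-ynal
Conditions: toluene, 90 °C
Reagents that add atoms: none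
Why: Wittig olefination with a formyl-stabilised ylide is reversible at the betaine/oxaphosphetane stage and should give the (E)-trisubstituted enal (C10=C11), the ylide reacting with the aliphatic aldehyde much faster than with the conjugated product.

Step 3
Reactants: 4 (E)-2-methyl-7-(trimethylsilyl)hept-2-en-6-ynal
Product: 6 (4R,5E)-5-methyl-10-(trimethylsilyl)deca-1,5-dien-9-yn-4-ol, via diisopinocampheylborinate 5 (not isolated)
Conditions: (+)-Ipc2BOMe, allylMgBr, Et2O, 0 °C → rt; then 4, −78 °C; then 30 % H2O2, aq. NaH2PO4/Na2HPO4 (pH 7), MeOH, 0 °C → rt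
Reagents that add atoms: allylmagnesium bromide, C=CC[Mg]Br; (+)-B-methoxydiisopinocampheylborane, COB([C@H]1C[C@H]2C[C@@H]([C@@H]1C)C2(C)C)[C@H]1C[C@H]2C[C@@H]([C@@H]1C)C2(C)C (supplies boron and the isopinocampheyl groups of 5 only)
Why: Brown allylboration through a chair Zimmerman–Traxler transition state, in which the (−)-α-pinene-derived isopinocampheyl groups should direct allyl to the Re face of the enal and set C12 as R; the buffered oxidative work-up spares the silyl alkyne.

Step 4
Reactants: 6 (4R,5E)-5-methyl-10-(trimethylsilyl)deca-1,5-dien-9-yn-4-ol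
Product: 7 (4R,5E)-4-(tert-butyldimethylsilyloxy)-5-methyl-10-(trimethylsilyl)deca-1,5-dien-9-yne
Conditions: t-BuMe2SiCl, imidazole, DMF, rt
Reagents that add atoms: tert-butyldimethylsilyl chloride, CC(C)(C)[Si](C)(C)Cl
Why: Imidazole-promoted silylation of the secondary allylic alcohol gives a bulky ether that tolerates AlMe3 and n-BuLi and keeps C12–O from directing the later vanadium epoxidation to C10=C11.

Step 5
Reactants: 7 (4R,5E)-4-(tert-butyldimethylsilyloxy)-5-methyl-10-(trimethylsilyl)deca-1,5-dien-9-yne; 8 2-methylbut-2-ene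
Product: 9 (5E,7R)-7-(tert-butyldimethylsilyloxy)-6,10-dimethyl-1-(trimethylsilyl)undeca-5,9-dien-1-yne
Conditions: second-generation Grubbs catalyst (5 mol %), 2-methylbut-2-ene (excess), CH2Cl2, 40 °C
Reagents that add atoms: none
Why: Olefin cross-metathesis of the terminal alkene with excess 2-methylbut-2-ene installs the isopropylidene terminus (C14=C15), while the trisubstituted C10=C11 alkene and the silyl-capped alkyne are poor partners for the ruthenium carbene.

Step 6
Reactants: 9 (5E,7R)-7-(tert-butyldimethylsilyloxy)-6,10-dimethyl-1-(trimethylsilyl)undeca-5,9-dien-1-yne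
Product: 10 (5E,7R)-7-(tert-butyldimethylsilyloxy)-6,10-dimethylundeca-5,9-dien-1-yne
Conditions: K2CO3, MeOH, rt
Reagents that add atoms: none
Why: Methoxide-mediated protodesilylation cleaves the alkynyl C–Si bond selectively, the O-silyl ether being stable to these conditions.

Step 7
Reactants: 10 (5E,7R)-7-(tert-butyldimethylsilyloxy)-6,10-dimethylundeca-5,9-dien-1-yne; 11 trimethylaluminium; 12 oxirane
Product: 15 (3E,7E,9R)-9-(tert-butyldimethylsilyloxy)-4,8,12-trimethyltrideca-3,7,11-trien-1-ol, via alkenyldimethylalane 13 (not isolated), via lithium alkenylalanate 14 (not isolated)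
Conditions: AlMe3 (2 equiv), Cp2ZrCl2 (25 mol %), CH2Cl2, 0 °C → rt; volatiles off; n-BuLi, hexane/THF, −30 °C; oxirane (excess), −30 °C → rt; aq. potassium sodium tartrate
Reagents that add atoms: n-butyllithium, [Li]CCCC (butyl and lithium of 14 only; nothing from it remains in 15)
Why: Zirconium-catalysed methylalumination (Negishi carboalumination) adds CH3 and aluminium syn across the terminal alkyne of 10, CH3 to the internal carbon C7 and aluminium to the terminal carbon C6, giving alane 13. n-BuLi converts 13 into the more nucleophilic alanate 14, whose sp2 carbon opens oxirane by SN2 attack with retention of alkene geometry, forming C5–C6 and the C4 hydroxyl; this is the known carboalumination/alanate–oxirane route to (E)-4-methylalk-3-en-1-ols. No ring is closed and no stereocentre is created; the step fixes the (E) geometry of C6=C7 (CH3 cis to C5, C8 trans to C5), which follows from syn addition and the regiochemistry intrinsic to terminal alkynes. The step needs chemoselectivity for the alkyne over the C10=C11 and C14=C15 alkenes and tolerance of the C12 silyl ether; unactivated trisubstituted alkenes are inert to Cp2ZrCl2/AlMe3 and the bulky silyl ether binds aluminium only weakly. Transfer of the alkenyl group in preference to methyl or butyl is the normal order for mixed alanates. The C4 hydroxyl created here is the handle that later directs epoxidation to C6=C7 alone among three trisubstituted alkenes.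

Step 8
Reactants: 15 (3E,7E,9R)-9-(tert-butyldimethylsilyloxy)-4,8,12-trimethyltrideca-3,7,11-trien-1-ol
Product: 16 2-{(2S,3S)-3-[(3E,5R)-5-(tert-butyldimethylsilyloxy)-4,8-dimethylnona-3,7-dien-1-yl]-3-methyloxiran-2-yl}ethanol
Conditions: VO(O-i-Pr)3 (2 mol %), C2-symmetric bishydroxamic acid ligand (4 mol %), cumene hydroperoxide, toluene, rt
Reagents that add atoms: cumene hydroperoxide, CC(C)(OO)c1ccccc1
Why: In this hydroxyl-directed asymmetric epoxidation of a homoallylic alcohol the C4 alkoxide binds the vanadium–bishydroxamate peroxide complex, which should deliver oxygen only to C6=C7 (the other alkenes have no free hydroxyl), the ligand choosing the face that gives 6S,7S while the (E) geometry fixes C5 and C8 trans.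

Step 9
Reactants: 16 2-{(2S,3S)-3-[(3E,5R)-5-(tert-butyldimethylsilyloxy)-4,8-dimethylnona-3,7-dien-1-yl]-3-methyloxiran-2-yl}ethanol
Product: 17 (2S,3S)-2-[(3E,5R)-5-(tert-butyldimethylsilyloxy)-4,8-dimethylnona-3,7-dien-1-yl]-3-(2-iodoethyl)-2-methyloxirane
Conditions: I2, PPh3, imidazole, CH2Cl2, 0 °C
Reagents that add atoms: iodine, II
Why: Appel-type iodination activates the primary C4 hydroxyl as an alkoxyphosphonium ion that iodide displaces by SN2, the imidazole buffer protecting the trisubstituted epoxide from acid.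

Step 10
Reactants: 18 but-2-yne-1,4-diol
Product: 19 1,4-bis(4-methoxybenzyloxy)but-2-yne
Conditions: NaH, 4-MeOC6H4CH2Cl, Bu4NI (cat.), THF/DMF, 0 °C → rt
Reagents that add atoms: 4-methoxybenzyl chloride, COc1ccc(CCl)cc1
Why: Double Williamson etherification of the primary propargylic diol gives ethers that survive organozinc and palladium chemistry and are removable oxidatively at the end.

Step 11
Reactants: 19 1,4-bis(4-methoxybenzyloxy)but-2-yne
Product: 21 (E)-2-iodo-1,4-bis(4-methoxybenzyloxy)but-2-ene, via alkenylstannane 20 (not isolated)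
Conditions: Bu3SnH, PdCl2(PPh3)2 (2 mol %), THF, rt; then I2, CH2Cl2, 0 °C
Reagents that add atoms: iodine, II; tributyltin hydride, CCCC[SnH](CCCC)CCCC (tin of 20 only)
Why: Palladium-catalysed hydrostannation adds Sn–H syn across the symmetrical alkyne (no regiochemical issue) and iododestannylation proceeds with retention, so the two CH2O arms end up cis as required for C1 and C3'.

Step 12
Reactants: 17 (2S,3S)-2-[(3E,5R)-5-(tert-butyldimethylsilyloxy)-4,8-dimethylnona-3,7-dien-1-yl]-3-(2-iodoethyl)-2-methyloxirane; 21 (E)-2-iodo-1,4-bis(4-methoxybenzyloxy)but-2-ene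
Product: 23 (2Z,6S,7S,10E,12R)-12-(tert-butyldimethylsilyloxy)-6,7-epoxy-1-(4-methoxybenzyloxy)-3-[(4-methoxybenzyloxy)methyl]-7,11,15-trimethylhexadeca-2,10,14-triene, via alkylzinc iodide 22 (not isolated)
Conditions: Zn dust (BrCH2CH2Br, Me3SiCl activation), THF, 35 °C; then 21, PdCl2(dppf) (5 mol %), THF, rt → 45 °C
Reagents that add atoms: zinc, [Zn] (in 22 only)
Why: In this sp3–sp2 Negishi coupling zinc inserts into the primary C–I bond and the weakly nucleophilic alkylzinc iodide transmetalates to the alkenylpalladium iodide from 21, reductive elimination forming C3–C4 with retention of alkene geometry while ethers, silyl ether and epoxide are tolerated.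

Step 13
Reactants: 23 (2Z,6S,7S,10E,12R)-12-(tert-butyldimethylsilyloxy)-6,7-epoxy-1-(4-methoxybenzyloxy)-3-[(4-methoxybenzyloxy)methyl]-7,11,15-trimethylhexadeca-2,10,14-triene
Product: 24 (2Z,6S,7S,10E,12R)-6,7-epoxy-1-(4-methoxybenzyloxy)-3-[(4-methoxybenzyloxy)methyl]-7,11,15-trimethylhexadeca-2,10,14-trien-12-ol
Conditions: Bu4NF, THF, rt
Reagents that add atoms: none
Why: Fluoride-induced desilylation cleaves the only silyl ether and leaves the benzylic ethers and the epoxide intact, without touching the C12 stereocentre.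

Step 14
Reactants: 24 (2Z,6S,7S,10E,12R)-6,7-epoxy-1-(4-methoxybenzyloxy)-3-[(4-methoxybenzyloxy)methyl]-7,11,15-trimethylhexadeca-2,10,14-trien-12-ol
Product: 25 (2Z,6S,7S,10E,12R)-6,7-epoxy-1-(4-methoxybenzyloxy)-3-[(4-methoxybenzyloxy)methyl]-7,11,15-trimethylhexadeca-2,10,14-trien-12-yl acetate
Conditions: Ac2O, pyridine, DMAP (cat.), CH2Cl2, rt
Reagents that add atoms: acetic anhydride, CC(=O)OC(C)=O
Why: DMAP-catalysed acylation of the only free hydroxyl occurs at oxygen, so the C12 configuration is retained.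

Step 15
Reactants: 25 (2Z,6S,7S,10E,12R)-6,7-epoxy-1-(4-methoxybenzyloxy)-3-[(4-methoxybenzyloxy)methyl]-7,11,15-trimethylhexadeca-2,10,14-trien-12-yl acetate
Product: 26 (2Z,6S,7S,10E,12R)-6,7-epoxy-1-hydroxy-3-(hydroxymethyl)-7,11,15-trimethylhexadeca-2,10,14-trien-12-yl acetate (CNP0252194.1)
Conditions: DDQ, CH2Cl2/aq. NaH2PO4–Na2HPO4 (pH 7), 0 °C
Reagents that add atoms: none
Why: Oxidative cleavage of the p-methoxybenzyl ethers by DDQ (benzylic hydride abstraction, then hydrolysis of the hemiacetal) under buffered conditions should release the two primary allylic alcohols while sparing the acetate, the epoxide and the alkenes.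

## Compound list

1 | 5-(trimethylsilyl)pent-4-yn-1-ol | C[Si](C)(C)C#CCCCO | starting material
2 | 5-(trimethylsilyl)pent-4-ynal | C[Si](C)(C)C#CCCC=O | intermediate
3 | 2-(triphenylphosphoranylidene)propanal | CC(C=O)=P(c1ccccc1)(c1ccccc1)c1ccccc1 | starting material
4 | (E)-2-methyl-7-(trimethylsilyl)hept-2-en-6-ynal | C[Si](C)(C)C#CCC/C=C(\C)C=O | intermediate
5 | (4R,5E)-5-methyl-10-(trimethylsilyl)deca-1,5-dien-9-yn-4-yl diisopinocampheylborinate ((−)-α-pinene series) | O([C@H](CC=C)/C(C)=C/CCC#C[Si](C)(C)C)B([C@H]1C[C@H]2C[C@@H]([C@@H]1C)C2(C)C)[C@H]1C[C@H]2C[C@@H]([C@@H]1C)C2(C)C | intermediate (not isolated)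
6 | (4R,5E)-5-methyl-10-(trimethylsilyl)deca-1,5-dien-9-yn-4-ol | O[C@H](CC=C)/C(C)=C/CCC#C[Si](C)(C)C | intermediate
7 | (4R,5E)-4-(tert-butyldimethylsilyloxy)-5-methyl-10-(trimethylsilyl)deca-1,5-dien-9-yne | CC(C)(C)[Si](C)(C)O[C@H](CC=C)/C(C)=C/CCC#C[Si](C)(C)C | intermediate
8 | 2-methylbut-2-ene | CC=C(C)C | starting material
9 | (5E,7R)-7-(tert-butyldimethylsilyloxy)-6,10-dimethyl-1-(trimethylsilyl)undeca-5,9-dien-1-yne | CC(C)(C)[Si](C)(C)O[C@H](CC=C(C)C)/C(C)=C/CCC#C[Si](C)(C)C | intermediate
10 | (5E,7R)-7-(tert-butyldimethylsilyloxy)-6,10-dimethylundeca-5,9-dien-1-yne (C6–C15 enyne, 12R) | CC(C)(C)[Si](C)(C)O[C@H](CC=C(C)C)/C(C)=C/CCC#C | intermediate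
11 | trimethylaluminium | C[Al](C)C | starting material
12 | oxirane | C1CO1 | starting material
13 | [(1E,5E,7R)-7-(tert-butyldimethylsilyloxy)-2,6,10-trimethylundeca-1,5,9-trien-1-yl]dimethylalane | CC(C)(C)[Si](C)(C)O[C@H](CC=C(C)C)/C(C)=C/CC/C(C)=C/[Al](C)C | intermediate (not isolated)
14 | lithium butyl[(1E,5E,7R)-7-(tert-butyldimethylsilyloxy)-2,6,10-trimethylundeca-1,5,9-trien-1-yl]dimethylaluminate | CC(C)(C)[Si](C)(C)O[C@H](CC=C(C)C)/C(C)=C/CC/C(C)=C/[Al-](C)(C)CCCC.[Li+] | intermediate (not isolated)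
15 | (3E,7E,9R)-9-(tert-butyldimethylsilyloxy)-4,8,12-trimethyltrideca-3,7,11-trien-1-ol (C4–C15 homoallylic alcohol; 6E,10E,12R in target numbering) | CC(C)(C)[Si](C)(C)O[C@H](CC=C(C)C)/C(C)=C/CC/C(C)=C/CCO | intermediate
16 | 2-{(2S,3S)-3-[(3E,5R)-5-(tert-butyldimethylsilyloxy)-4,8-dimethylnona-3,7-dien-1-yl]-3-methyloxiran-2-yl}ethanol | CC(C)(C)[Si](C)(C)O[C@H](CC=C(C)C)/C(C)=C/CC[C@]1(C)O[C@H]1CCO | intermediate
17 | (2S,3S)-2-[(3E,5R)-5-(tert-butyldimethylsilyloxy)-4,8-dimethylnona-3,7-dien-1-yl]-3-(2-iodoethyl)-2-methyloxirane | CC(C)(C)[Si](C)(C)O[C@H](CC=C(C)C)/C(C)=C/CC[C@]1(C)O[C@H]1CCI | intermediate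
18 | but-2-yne-1,4-diol | OCC#CCO | starting material
19 | 1,4-bis(4-methoxybenzyloxy)but-2-yne | COc1ccc(COCC#CCOCc2ccc(OC)cc2)cc1 | intermediate
20 | (E)-[1,4-bis(4-methoxybenzyloxy)but-2-en-2-yl]tributylstannane | CCCC[Sn](CCCC)(CCCC)/C(COCc1ccc(OC)cc1)=C/COCc1ccc(OC)cc1 | intermediate (not isolated)
21 | (E)-2-iodo-1,4-bis(4-methoxybenzyloxy)but-2-ene | I/C(COCc1ccc(OC)cc1)=C/COCc1ccc(OC)cc1 | intermediate
22 | {2-[(2S,3S)-3-[(3E,5R)-5-(tert-butyldimethylsilyloxy)-4,8-dimethylnona-3,7-dien-1-yl]-3-methyloxiran-2-yl]ethyl}zinc iodide | CC(C)(C)[Si](C)(C)O[C@H](CC=C(C)C)/C(C)=C/CC[C@]1(C)O[C@H]1CC[Zn]I | intermediate (not isolated)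
23 | (2Z,6S,7S,10E,12R)-12-(tert-butyldimethylsilyloxy)-6,7-epoxy-1-(4-methoxybenzyloxy)-3-[(4-methoxybenzyloxy)methyl]-7,11,15-trimethylhexadeca-2,10,14-triene | CC(C)(C)[Si](C)(C)O[C@H](CC=C(C)C)/C(C)=C/CC[C@]1(C)O[C@H]1CC/C(COCc1ccc(OC)cc1)=C/COCc1ccc(OC)cc1 | intermediate
24 | (2Z,6S,7S,10E,12R)-6,7-epoxy-1-(4-methoxybenzyloxy)-3-[(4-methoxybenzyloxy)methyl]-7,11,15-trimethylhexadeca-2,10,14-trien-12-ol | O[C@H](CC=C(C)C)/C(C)=C/CC[C@]1(C)O[C@H]1CC/C(COCc1ccc(OC)cc1)=C/COCc1ccc(OC)cc1 | intermediate
25 | (2Z,6S,7S,10E,12R)-6,7-epoxy-1-(4-methoxybenzyloxy)-3-[(4-methoxybenzyloxy)methyl]-7,11,15-trimethylhexadeca-2,10,14-trien-12-yl acetate | CC(=O)O[C@H](CC=C(C)C)/C(C)=C/CC[C@]1(C)O[C@H]1CC/C(COCc1ccc(OC)cc1)=C/COCc1ccc(OC)cc1 | intermediate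
26 | (2Z,6S,7S,10E,12R)-6,7-epoxy-1-hydroxy-3-(hydroxymethyl)-7,11,15-trimethylhexadeca-2,10,14-trien-12-yl acetate | CC(=O)O[C@H](CC=C(C)C)/C(C)=C/CC[C@]1(C)O[C@H]1CC/C(=C/CO)CO | target

## Step count and risks

Total steps: 15. Longest linear sequence: 13 (steps 1–9 and 12–15, from compound 1); the iodoalkene 21 takes 2 steps (10 and 11).

Steps most likely to fail:

Step 12. Zinc insertion next to the oxirane may be accompanied by zinc iodide-promoted opening or rearrangement of the trisubstituted epoxide, by 3-exo closure of the C4 carbanion onto C6, or by β-hydride elimination at palladium that erodes the coupling. The fallback reverses the polarity so that C4 never carries a metal. It sets out from 21 and 17: iodine–magnesium exchange on 21 (i-PrMgCl·LiCl, THF, −20 °C) should give the configurationally stable (E)-[1,4-bis(4-methoxybenzyloxy)but-2-en-2-yl]magnesium chloride F1, which is coupled with the primary iodide 17 under copper catalysis (Li2CuCl4 cat., THF, −20 → 0 °C). The much more hindered trisubstituted epoxide should be left alone, and the sequence comes back to the route at 23.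

Step 8. The epoxidation is purely reagent-controlled (C12 is too remote to help), so poor facial selectivity, the wrong facial sense of the chosen ligand antipode, or background non-directed oxidation would give the wrong or mixed epoxide configuration. The fallback moves the asymmetric step to an allylic alcohol and sets out from 10:
- Methylalumination as in step 7, with alanate 14 trapped by paraformaldehyde instead of oxirane, should give (2E,6E,8R)-8-(tert-butyldimethylsilyloxy)-3,7,11-trimethyldodeca-2,6,10-trien-1-ol F2.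
- Sharpless asymmetric epoxidation (Ti(O-i-Pr)4, L-(+)-diethyl tartrate, t-BuOOH, 4 Å molecular sieves, CH2Cl2, −20 °C) should give the (2S,3S)-epoxy alcohol [(2S,3S)-3-[(3E,5R)-5-(tert-butyldimethylsilyloxy)-4,8-dimethylnona-3,7-dien-1-yl]-3-methyloxiran-2-yl]methanol F3, the same sense as for geraniol.
- (CF3SO2)2O with 2,6-lutidine at −78 °C gives the epoxy triflate F4.
- Copper-catalysed displacement with (i-PrO)Me2SiCH2MgCl (CuI cat., THF, −40 °C) adds C4 as the silane isopropoxydimethyl{2-[(2S,3S)-3-[(3E,5R)-5-(tert-butyldimethylsilyloxy)-4,8-dimethylnona-3,7-dien-1-yl]-3-methyloxiran-2-yl]ethyl}silane F5.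
- Tamao oxidation (H2O2, KF, KHCO3, THF/MeOH, rt) converts C–Si into the C4 hydroxyl and comes back to the route at 16.

Step 7. Transfer of the alkenyl group from the alanate to oxirane may be incomplete or accompanied by competing butyl or methyl transfer and by protodealumination, which would lower the throughput of the key bond formation. The fallback separates the two events and sets out from 10: the alane 13 is formed as before and cleaved with I2 (THF, −30 °C) to the alkenyl iodide (1E,5E,7R)-7-(tert-butyldimethylsilyloxy)-1-iodo-2,6,10-trimethylundeca-1,5,9-triene F6, with retention of geometry. Iodine–lithium exchange (t-BuLi, Et2O, −78 °C) should give the alkenyllithium [(1E,5E,7R)-7-(tert-butyldimethylsilyloxy)-2,6,10-trimethylundeca-1,5,9-trien-1-yl]lithium F7, which opens oxirane in the presence of BF3·OEt2 at −78 °C and comes back to the route at 15.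

Further compounds
F1 | step 12 | (E)-[1,4-bis(4-methoxybenzyloxy)but-2-en-2-yl]magnesium chloride | Cl[Mg]/C(COCc1ccc(OC)cc1)=C/COCc1ccc(OC)cc1
F2 | step 8 | (2E,6E,8R)-8-(tert-butyldimethylsilyloxy)-3,7,11-trimethyldodeca-2,6,10-trien-1-ol | CC(C)(C)[Si](C)(C)O[C@H](CC=C(C)C)/C(C)=C/CC/C(C)=C/CO
F3 | step 8 | [(2S,3S)-3-[(3E,5R)-5-(tert-butyldimethylsilyloxy)-4,8-dimethylnona-3,7-dien-1-yl]-3-methyloxiran-2-yl]methanol | CC(C)(C)[Si](C)(C)O[C@H](CC=C(C)C)/C(C)=C/CC[C@]1(C)O[C@H]1CO
F4 | step 8 | [(2S,3S)-3-[(3E,5R)-5-(tert-butyldimethylsilyloxy)-4,8-dimethylnona-3,7-dien-1-yl]-3-methyloxiran-2-yl]methyl trifluoromethanesulfonate | CC(C)(C)[Si](C)(C)O[C@H](CC=C(C)C)/C(C)=C/CC[C@]1(C)O[C@H]1COS(=O)(=O)C(F)(F)F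
F5 | step 8 | isopropoxydimethyl{2-[(2S,3S)-3-[(3E,5R)-5-(tert-butyldimethylsilyloxy)-4,8-dimethylnona-3,7-dien-1-yl]-3-methyloxiran-2-yl]ethyl}silane | CC(C)(C)[Si](C)(C)O[C@H](CC=C(C)C)/C(C)=C/CC[C@]1(C)O[C@H]1CC[Si](C)(C)OC(C)C
F6 | step 7 | (1E,5E,7R)-7-(tert-butyldimethylsilyloxy)-1-iodo-2,6,10-trimethylundeca-1,5,9-triene | CC(C)(C)[Si](C)(C)O[C@H](CC=C(C)C)/C(C)=C/CC/C(C)=C/I
F7 | step 7 | [(1E,5E,7R)-7-(tert-butyldimethylsilyloxy)-2,6,10-trimethylundeca-1,5,9-trien-1-yl]lithium | CC(C)(C)[Si](C)(C)O[C@H](CC=C(C)C)/C(C)=C/CC/C(C)=C/[Li]
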